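## Analysis of the target

The target is the 4‑hydroxybenzoate of a daucane (carotane) triol, a trans‑fused bicyclo[5.3.0]decene. Daucane numbering is used throughout: C1 is the quaternary ring‑fusion carbon with the angular methyl, C2 and C3 are the cyclopentane methylenes, C4 is the tertiary carbinol bearing the isopropyl group, C5 is the ring‑fusion CH, C6 is the ester carbinol, C7 is a methylene, C8 is the tertiary allylic carbinol (its methyl is C14), and C9=C10 is the cis alkene that closes the seven‑membered ring back to C1. The five stereocentres are (1R,4R,5S,6S,8R). With the C1 methyl defining the β face, the C4 hydroxyl is β, H‑5 is α (trans fusion), and the C6 ester oxygen and C8 hydroxyl are both α; O4/O6 are therefore 1,3‑anti across C5 and O6/O8 are 1,3‑syn on the ring. C1, C5 and C4 form a contiguous triad (quaternary carbon, methine, fully substituted carbinol), and the C1–C5 bond between them is the most congested bond in the molecule. Sensitive groups are the tertiary allylic alcohol at C8 (ionisation, dehydration), the tertiary C4 alcohol β to C6 (retro‑aldol or dehydration whenever C6 is a ketone), C5 (epimerisable at the C6 ketone stage), the aryl ester (hydride, organometallics) and the free phenol. The difficulty is to build the seven‑membered ring and the C1/C5/C4 triad with trans fusion, and to place the C8 oxygen on the α face, which is the face a carbon nucleophile would take at a C8 ketone.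

## Retrosynthetic reasoning

**23 ⇒ 20 + 21 (C6–O acyl bond).** The ester is cut last because it would not survive the hydride steps. In triol 20 the C6 hydroxyl is the only secondary one, so acylation with 21 needs no protecting group on the skeleton. The phenol travels as its acetate (22) and is released in the same flask.

**20 ⇒ 19 ⇒ 18 (C8–O bond and C14–H bond).** The C8 carbinol is traced to an exocyclic C8=C14 methylene. Oxygen is delivered to C8 by the C6 hydroxyl (α, homoallylic), which fixes O8 as α, and hydride then opens epoxide 19 at the primary C14 to make the methyl. This avoids adding a carbon nucleophile to a C8 ketone, which would leave the hydroxyl on the wrong face, and it means C8 needs no oxidation‑state change after ring construction.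

**18 ⇒ 17 (C6–H bond).** The 1,3‑anti relation of O4 and O6 is the signature of an intramolecular hydride delivery from the C4 hydroxyl to a C6 ketone.

**17 ⇒ 15, via 16 (C1–C5 and C7–C8; key disconnection).** C5–C6–C7 with oxygen on the central carbon is an oxyallyl unit. C1=C10–C9=C8 is a diene in which C8 is the central carbon of an allene, so C14 emerges as the exocyclic methylene. The C4–O bond next to C5 is the remnant of an epoxide whose C5–O bond is the leaving group. Cutting the most hindered bond (C1–C5), which both rings share, opens both rings at once. The precursor 15 is acyclic with two stereocentres; the product is the bicycle with the complete C1/C5/C4 triad.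

**15 ⇒ 14 ⇒ 13 ⇒ 11, via 12 (enol silane; C6–C7 bond).** The enol silane comes from methyl ketone 14. The ketone methyl (C7) is added to aldehyde 12, so that the epoxide can be made from a primary allylic alcohol, the substrate class where catalytic asymmetric epoxidation is most reliable.

**11 ⇒ 10 (the two epoxide C–O bonds).** A Sharpless epoxidation is the only step that introduces absolute configuration. The E geometry of the C4=C5 alkene (C6 cis to C3) becomes, after inversion at C5 in the key step, the cis relation of O4 and C6 on the cyclopentane. No other alkene of 10 is an allylic alcohol.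

**10 ⇒ 7 + 8 (C1–CH3 and C9–C10 bonds).** Methylmetalation of the terminal alkyne of 7 sets the E‑trisubstituted C1=C10 alkene (tether trans to C9, as the trans fusion requires). The alkenyl metal is joined to 8 in the SN2′ sense to give the allene.

**7 ⇒ 5, via 6; 5 ⇒ 2 + 3, via 4; 2 ⇒ 1 (C3–C4 bond).** Cross‑coupling of Z enol triflate 2 with Grignard reagent 4 (from 3) proceeds with retention and fixes the C4=C5 geometry. 2 comes from β‑keto ester 1.

## Alternatives that were turned down

**Alternative 1:** the textbook cut, ring‑closing metathesis of the C9=C10 bond. The forward key step is closure of seco‑diene A1 (a cyclopentane carrying a vinyl group on C1 and the C5 side chain ending in the C8 vinyl carbinol) with a ruthenium alkylidene. It was turned down because the metathesis creates no stereocentre: all five, including the C1/C5/C4 triad and the remote C8 carbinol, would have to be built one by one on a cyclopentane beforehand. Both olefins are of the least reactive kind (vinyl on a quaternary carbon, vinyl on a tertiary carbinol), so closure to a trans‑fused cycloheptene would be slow against dimerisation. The step count to A1 would exceed that of the whole route below.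

**Alternative 2:** a Rh‑catalysed (5+2) cycloaddition forming C1–C5 and C6–C7. The forward key step converts ynyl vinylcyclopropane A2 (cyclopropane = C7, C8, C9, with C8 carrying CH3 and OSi; alkyne = C5≡C6) into bicyclic diene A3. It was turned down for three reasons. The quaternary C1 would be set only under remote influence of C4 and C8, with no element comparable to an epoxide inversion to enforce it. The cyclopropanol ether needs its own asymmetric synthesis and must be matched with the separately made C4 carbinol. A3 has a C5=C6 alkene where the target needs H‑5 and O‑6, so a hydroboration would have to choose the trisubstituted ring‑fusion alkene over the disubstituted C9=C10 and also deliver the trans fusion, which is unlikely on steric grounds.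

**Alternative 3:** an intramolecular aldol cyclopentannulation forming C4–C5. The forward key step is addition of the C5 enolate of cycloheptenone A4 to its pendant isopropyl ketone. It was turned down because enolisation of A4 should prefer C7 (α to the ketone and allylic to the diene) over C5. A tertiary β‑ketol is formed reversibly and tends to the cis‑fused isomer or to dehydration, and the C4 configuration (OH versus isopropyl) has no controlling element. The quaternary C1 would still need a separate asymmetric step, so the key step would close one ring and set two stereocentres without control.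

Key step: step 9

## Route

Assumption: the silyl triflate‑catalysed (4+3) reaction of the epoxy enolsilane is taken to follow an SN2‑type course with inversion at the epoxide carbon C5, so that the epoxide configuration is transferred to the ring fusion.

Step 1
Reactants: 1 methyl 4-methyl-3-oxopentanoate
Product: 2 methyl (2Z)-4-methyl-3-{[(trifluoromethyl)sulfonyl]oxy}pent-2-enoate
Conditions: Tf2O, sat. aq. LiOH, toluene, 5 °C
Reagents that add atoms: trifluoromethanesulfonic anhydride, O=S(=O)(OS(=O)(=O)C(F)(F)F)C(F)(F)F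
Why: O‑triflation of the chelated lithium enolate of the β‑keto ester (enol triflate formation); chelation holds the enolate oxygen cis to the ester, so the Z triflate should form, and this geometry later becomes the C4=C5 geometry.

Step 2
Reactants: 2 methyl (2Z)-4-methyl-3-{[(trifluoromethyl)sulfonyl]oxy}pent-2-enoate; 3 (4-bromobut-1-yn-1-yl)trimethylsilane
Product: 5 methyl (2E)-3-(propan-2-yl)-7-(trimethylsilyl)hept-2-en-6-ynoate, via Grignard reagent 4 (not isolated)
Conditions: 3, Mg, THF; then 2, Fe(acac)3 (5 mol%), THF/NMP, −30 °C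
Reagents that add atoms: none
Why: Iron‑catalysed Kumada‑type cross‑coupling of an alkenyl triflate with a primary alkyl Grignard reagent goes with retention of alkene geometry and is fast enough at −30 °C to spare the ester; the new chain therefore ends cis to the ester (2E alkene).

Step 3
Reactants: 5 methyl (2E)-3-(propan-2-yl)-7-(trimethylsilyl)hept-2-en-6-ynoate
Product: 7 (2E)-3-(propan-2-yl)hept-2-en-6-yn-1-ol, via silylated enynol 6 (not isolated)
Conditions: DIBAL-H, CH2Cl2, −78 → 0 °C; Rochelle salt work-up; crude in K2CO3, MeOH, rt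
Reagents that add atoms: none
Why: 1,2‑Reduction of the enoate to the allylic alcohol by DIBAL‑H, followed by base‑mediated methanolysis of the alkynyl C–Si bond; the trisubstituted alkene geometry is not touched.

Step 4
Reactants: 7 (2E)-3-(propan-2-yl)hept-2-en-6-yn-1-ol; 8 3-bromoprop-1-yne (propargyl bromide)
Product: 10 (2E,6E)-6-methyl-3-(propan-2-yl)deca-2,6,8,9-tetraen-1-ol, via alkenylalane 9 (not isolated)
Conditions: Me3Al, Cp2ZrCl2 (cat.), CH2Cl2, 0 °C → rt; volatiles removed; then 8, Pd(PPh3)4 (5 mol%), ZnCl2 (cat.), THF, 0 °C → rt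
Reagents that add atoms: trimethylaluminium, C[Al](C)C
Why: Zirconium‑catalysed Negishi methylalumination adds CH3 and Al syn across the terminal alkyne with the metal on the terminal carbon, giving the E alkenylalane (hydroxyl carried as its aluminium alkoxide). Pd‑catalysed coupling with the propargylic bromide goes through an allenyl–palladium species and should give the vinylallene with retention of the alkene geometry.

Step 5
Reactants: 10 (2E,6E)-6-methyl-3-(propan-2-yl)deca-2,6,8,9-tetraen-1-ol
Product: 11 [(2R,3R)-3-[(3E)-3-methylhepta-3,5,6-trien-1-yl]-3-(propan-2-yl)oxiran-2-yl]methanol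
Conditions: Ti(OiPr)4 (cat.), D-(−)-diethyl tartrate (cat.), t-BuOOH, 4 Å MS, CH2Cl2, −20 °C
Reagents that add atoms: tert-butyl hydroperoxide, CC(C)(C)OO
Why: Katsuki–Sharpless asymmetric epoxidation; with the D‑(−)‑tartrate the oxygen is delivered to the face that gives the (2R,3R) epoxide (C4 and C5 of the target numbering). Only the allylic alcohol alkene reacts, since the other C=C bonds have no directing hydroxyl.

Step 6
Reactants: 11 [(2R,3R)-3-[(3E)-3-methylhepta-3,5,6-trien-1-yl]-3-(propan-2-yl)oxiran-2-yl]methanol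
Product: 13 1-[(2R,3R)-3-[(3E)-3-methylhepta-3,5,6-trien-1-yl]-3-(propan-2-yl)oxiran-2-yl]ethan-1-ol (both carbinol epimers), via epoxy aldehyde 12 (not isolated)
Conditions: (COCl)2, DMSO, Et3N, CH2Cl2, −78 °C; then MeMgBr, −78 → −40 °C
Reagents that add atoms: methylmagnesium bromide, C[Mg]Br
Why: Swern oxidation to the sensitive epoxy aldehyde and Grignard addition in the same flask avoid its isolation; the new carbinol centre does not matter because it is oxidised in step 7.

Step 7
Reactants: 13 1-[(2R,3R)-3-[(3E)-3-methylhepta-3,5,6-trien-1-yl]-3-(propan-2-yl)oxiran-2-yl]ethan-1-ol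
Product: 14 1-[(2S,3R)-3-[(3E)-3-methylhepta-3,5,6-trien-1-yl]-3-(propan-2-yl)oxiran-2-yl]ethan-1-one
Conditions: Dess–Martin periodinane, CH2Cl2, 0 °C → rt
Reagents that add atoms: none
Why: Dess–Martin oxidation of a secondary alcohol under near‑neutral conditions should leave the epoxide, the allene and the α stereocentre intact (the descriptor at the oxirane carbon changes only through CIP priorities).

Step 8
Reactants: 14 1-[(2S,3R)-3-[(3E)-3-methylhepta-3,5,6-trien-1-yl]-3-(propan-2-yl)oxiran-2-yl]ethan-1-one
Product: 15 triethyl({1-[(2S,3R)-3-[(3E)-3-methylhepta-3,5,6-trien-1-yl]-3-(propan-2-yl)oxiran-2-yl]ethenyl}oxy)silane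
Conditions: LiHMDS, TESCl, THF, −78 °C
Reagents that add atoms: chlorotriethylsilane, CC[Si](Cl)(CC)CC
Why: Kinetic deprotonation of the methyl ketone at CH3 (the oxirane C–H is far less acidic) with in situ O‑silylation gives the enol silane, the latent 2‑siloxyallyl unit.

Step 9
Reactants: 15 triethyl({1-[(2S,3R)-3-[(3E)-3-methylhepta-3,5,6-trien-1-yl]-3-(propan-2-yl)oxiran-2-yl]ethenyl}oxy)silane
Product: 17 (3R,3aR,8aR)-3-hydroxy-8a-methyl-6-methylidene-3-(propan-2-yl)-2,3,3a,5,6,8a-hexahydroazulen-4(1H)-one (4β-hydroxy-dauca-8(14),9-dien-6-one), via triethylsilyl ether 16 (not isolated)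
Conditions: TESOTf (10 mol%), CH2Cl2, −78 °C; then HF·pyridine, pyridine, THF, 0 °C
Reagents that add atoms: none
Why: Proposed new method: TESOTf silylates the epoxide oxygen, the C5–O bond (allylic to the enol silane) ionises with backside attack by the diene terminus C1, and the enol silane carbon C7 then closes onto the allene central carbon C8 of the resulting allenyl‑stabilised cation, leaving C8 with its exocyclic methylene and returning the silyl cation to the catalytic cycle. The closest known reaction type is the silyl triflate‑catalysed (4+3) cycloaddition of epoxy enolsilanes with furans and dienes, including tethered cases that give bicyclo[5.3.0] ketones; a vinylallene as the 4π partner is known from Diels–Alder chemistry only. The cyclopentane closes in a 5‑exo mode (exo to both the C1=C10 π bond and the breaking C5–O bond), and the cycloheptene closes in the second bond‑forming event, C7 to C8, completing the (4+3) array. C4 is carried over from the Sharpless epoxide, and C5 follows from it by inversion, which, with the E‑derived epoxide, places C6 cis to the C4 oxygen. C1 is set relative to C5 by an extended (exo‑type) transition state on the E alkene, which puts the methyl cis to C6 and gives the trans fusion. The step needs attack at the diene terminus C1 and not at C10 (Prins or (3+2) closure); only attack at C1 leaves a conjugated cation, and that should secure it. It needs ionisation at C5 and not at the tertiary C4, which the enol silane should secure. It needs the extended over the compact transition state, which the bulky triethylsiloxy group on C6 should favour, while the sp‑hybridised C8, having no inside hydrogen, should let the diene reach the s‑cis geometry despite the inside methyl on C1. Buffered fluoride then cleaves the tertiary silyl ether 16 without enolising the ketone.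

Step 10
Reactants: 17 (3R,3aR,8aR)-3-hydroxy-8a-methyl-6-methylidene-3-(propan-2-yl)-2,3,3a,5,6,8a-hexahydroazulen-4(1H)-one
Product: 18 (3R,3aS,4S,8aR)-8a-methyl-6-methylidene-3-(propan-2-yl)-1,2,3,3a,4,5,6,8a-octahydroazulene-3,4-diol (dauca-8(14),9-diene-4β,6α-diol)
Conditions: Me4NBH(OAc)3, MeCN/AcOH, −30 °C
Reagents that add atoms: none
Why: Evans–Saksena reduction: ligand exchange puts boron on the C4 oxygen and hydride is delivered intramolecularly to the β face of the C6 ketone, which should give the 1,3‑anti diol (6α‑OH). The cold, mildly acidic medium avoids enolisation, retro‑aldol cleavage and migration of the exocyclic alkene.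

Step 11
Reactants: 18 (3R,3aS,4S,8aR)-8a-methyl-6-methylidene-3-(propan-2-yl)-1,2,3,3a,4,5,6,8a-octahydroazulene-3,4-diol
Product: 19 (3R,3aS,4S,6R,8aR)-8a-methyl-3-(propan-2-yl)-1,2,3,3a,4,5-hexahydro-8aH-spiro[azulene-6,2'-oxirane]-3,4-diol (the 8α,14-epoxide of 18)
Conditions: VO(acac)2 (cat.), t-BuOOH, toluene, 0 °C
Reagents that add atoms: tert-butyl hydroperoxide, CC(C)(C)OO
Why: Vanadium‑catalysed hydroxyl‑directed epoxidation: the homoallylic C6–OH binds vanadium and delivers oxygen to the α face of the exocyclic C8=C14 bond, the more nucleophilic 1,1‑disubstituted end of the diene. The C9=C10 bond is out of reach and shielded by the quaternary C1.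

Step 12
Reactants: 19 (3R,3aS,4S,6R,8aR)-8a-methyl-3-(propan-2-yl)-1,2,3,3a,4,5-hexahydro-8aH-spiro[azulene-6,2'-oxirane]-3,4-diol
Product: 20 (3R,3aS,4S,6R,8aR)-6,8a-dimethyl-3-(propan-2-yl)-1,2,3,3a,4,5,6,8a-octahydroazulene-3,4,6-triol (dauc-9-ene-4β,6α,8α-triol)
Conditions: LiEt3BH, THF, 0 °C → rt
Reagents that add atoms: none
Why: Reductive SN2 opening of the epoxide by hydride at the primary carbon C14 turns C14 into the methyl group and leaves the C8–O bond, hence the 8α hydroxyl, untouched. SN2′ attack at C10 is blocked by the adjacent quaternary C1.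

Step 13
Reactants: 20 (3R,3aS,4S,6R,8aR)-6,8a-dimethyl-3-(propan-2-yl)-1,2,3,3a,4,5,6,8a-octahydroazulene-3,4,6-triol; 21 4-(chlorocarbonyl)phenyl acetate (4-acetoxybenzoyl chloride)
Product: 23 (3R,3aS,4S,6R,8aR)-3,6-dihydroxy-6,8a-dimethyl-3-(propan-2-yl)-1,2,3,3a,4,5,6,8a-octahydroazulen-4-yl 4-hydroxybenzoate (CNP0280165.4), via acetoxybenzoate 22 (not isolated)
Conditions: 21, Et3N, DMAP (cat.), CH2Cl2, 0 °C; then pyrrolidine, rt
Reagents that add atoms: none
Why: DMAP‑catalysed acylation is selective for the only secondary hydroxyl (C4 and C8 are tertiary). Aminolysis of the phenolic acetate is much faster than attack on the hindered, electron‑rich secondary benzoate, and the basic medium protects the tertiary allylic alcohol.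

## Compound list

1 | methyl 4-methyl-3-oxopentanoate | COC(=O)CC(=O)C(C)C | starting material
2 | methyl (2Z)-4-methyl-3-{[(trifluoromethyl)sulfonyl]oxy}pent-2-enoate | COC(=O)/C=C(\OS(=O)(=O)C(F)(F)F)C(C)C | intermediate
3 | (4-bromobut-1-yn-1-yl)trimethylsilane | C[Si](C)(C)C#CCCBr | starting material
4 | [4-(trimethylsilyl)but-3-yn-1-yl]magnesium bromide | C[Si](C)(C)C#CCC[Mg]Br | intermediate (not isolated)
5 | methyl (2E)-3-(propan-2-yl)-7-(trimethylsilyl)hept-2-en-6-ynoate | COC(=O)/C=C(\CCC#C[Si](C)(C)C)C(C)C | intermediate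
6 | (2E)-3-(propan-2-yl)-7-(trimethylsilyl)hept-2-en-6-yn-1-ol | OC/C=C(\CCC#C[Si](C)(C)C)C(C)C | intermediate (not isolated)
7 | (2E)-3-(propan-2-yl)hept-2-en-6-yn-1-ol | OC/C=C(\CCC#C)C(C)C | intermediate
8 | 3-bromoprop-1-yne (propargyl bromide) | C#CCBr | starting material
9 | {[(2E,6E)-7-(dimethylalumanyl)-6-methyl-3-(propan-2-yl)hepta-2,6-dien-1-yl]oxy}dimethylalumane | C[Al](C)OC/C=C(\CC/C(C)=C/[Al](C)C)C(C)C | intermediate (not isolated)
10 | (2E,6E)-6-methyl-3-(propan-2-yl)deca-2,6,8,9-tetraen-1-ol | OC/C=C(\CC/C(C)=C/C=C=C)C(C)C | intermediate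
11 | [(2R,3R)-3-[(3E)-3-methylhepta-3,5,6-trien-1-yl]-3-(propan-2-yl)oxiran-2-yl]methanol | CC(C)[C@@]1(CC/C(C)=C/C=C=C)O[C@@H]1CO | intermediate
12 | (2S,3R)-3-[(3E)-3-methylhepta-3,5,6-trien-1-yl]-3-(propan-2-yl)oxirane-2-carbaldehyde | CC(C)[C@@]1(CC/C(C)=C/C=C=C)O[C@@H]1C=O | intermediate (not isolated)
13 | 1-[(2R,3R)-3-[(3E)-3-methylhepta-3,5,6-trien-1-yl]-3-(propan-2-yl)oxiran-2-yl]ethan-1-ol (carbinol epimers) | CC(C)[C@@]1(CC/C(C)=C/C=C=C)O[C@@H]1C(C)O | intermediate
14 | 1-[(2S,3R)-3-[(3E)-3-methylhepta-3,5,6-trien-1-yl]-3-(propan-2-yl)oxiran-2-yl]ethan-1-one | CC(C)[C@@]1(CC/C(C)=C/C=C=C)O[C@@H]1C(C)=O | intermediate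
15 | triethyl({1-[(2S,3R)-3-[(3E)-3-methylhepta-3,5,6-trien-1-yl]-3-(propan-2-yl)oxiran-2-yl]ethenyl}oxy)silane | CC(C)[C@@]1(CC/C(C)=C/C=C=C)O[C@@H]1C(=C)O[Si](CC)(CC)CC | intermediate
16 | (3R,3aR,8aR)-8a-methyl-6-methylidene-3-(propan-2-yl)-3-[(triethylsilyl)oxy]-2,3,3a,5,6,8a-hexahydroazulen-4(1H)-one | CC(C)[C@]1(O[Si](CC)(CC)CC)CC[C@]2(C)C=CC(=C)CC(=O)[C@H]21 | intermediate (not isolated)
17 | (3R,3aR,8aR)-3-hydroxy-8a-methyl-6-methylidene-3-(propan-2-yl)-2,3,3a,5,6,8a-hexahydroazulen-4(1H)-one | CC(C)[C@]1(O)CC[C@]2(C)C=CC(=C)CC(=O)[C@H]21 | intermediate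
18 | (3R,3aS,4S,8aR)-8a-methyl-6-methylidene-3-(propan-2-yl)-1,2,3,3a,4,5,6,8a-octahydroazulene-3,4-diol | CC(C)[C@]1(O)CC[C@]2(C)C=CC(=C)C[C@H](O)[C@H]21 | intermediate
19 | (3R,3aS,4S,6R,8aR)-8a-methyl-3-(propan-2-yl)-1,2,3,3a,4,5-hexahydro-8aH-spiro[azulene-6,2'-oxirane]-3,4-diol | CC(C)[C@]1(O)CC[C@]2(C)C=C[C@]3(OC3)C[C@H](O)[C@H]21 | intermediate
20 | (3R,3aS,4S,6R,8aR)-6,8a-dimethyl-3-(propan-2-yl)-1,2,3,3a,4,5,6,8a-octahydroazulene-3,4,6-triol | CC(C)[C@]1(O)CC[C@]2(C)C=C[C@](C)(O)C[C@H](O)[C@H]21 | intermediate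
21 | 4-(chlorocarbonyl)phenyl acetate | CC(=O)Oc1ccc(cc1)C(Cl)=O | starting material
22 | (3R,3aS,4S,6R,8aR)-3,6-dihydroxy-6,8a-dimethyl-3-(propan-2-yl)-1,2,3,3a,4,5,6,8a-octahydroazulen-4-yl 4-(acetyloxy)benzoate | CC(C)[C@]1(O)CC[C@]2(C)C=C[C@](C)(O)C[C@H](OC(=O)c3ccc(OC(C)=O)cc3)[C@H]21 | intermediate (not isolated)
23 | (3R,3aS,4S,6R,8aR)-3,6-dihydroxy-6,8a-dimethyl-3-(propan-2-yl)-1,2,3,3a,4,5,6,8a-octahydroazulen-4-yl 4-hydroxybenzoate | CC(C)[C@]1(O)CC[C@]2(C)C=C[C@](C)(O)C[C@H](OC(=O)c3ccc(O)cc3)[C@H]21 | target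

## Step count and least certain steps

Total: 13 steps. Longest linear sequence: 13 steps (1 → 23); 3, 8 and 21 are commercial inputs.

**Step 9 (key step, Proposed new method).** Four processes are most likely to go wrong.
- Closure through C10 instead of C1 (Prins‑type cyclohexane or (3+2) cyclopentanone formation), because C1 is fully substituted and the C1–C5 bond is congested.
- Ionisation at the tertiary C4 followed by a hydride shift (Meinwald rearrangement).
- Loss of the extended/compact preference, which would give the cis‑fused C1 epimer; the inside methyl on C1 lies under C6 in the extended transition state.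
- Acid‑promoted migration of the exocyclic alkene of 17 into conjugation with the ketone.

The fallback keeps the oxyallyl precursor but returns to a plain butadiene tether, the class for which this cycloaddition has precedent; it sets out from 7 and returns at 18. Methylalumination of 7 as in step 4, but with Pd‑catalysed coupling to vinyl bromide, gives (2E,6E)-6-methyl-3-(propan-2-yl)nona-2,6,8-trien-1-ol F1. Sharpless epoxidation as in step 5 gives [(2R,3R)-3-[(3E)-3-methylhexa-3,5-dien-1-yl]-3-(propan-2-yl)oxiran-2-yl]methanol F2. Swern oxidation gives (2S,3R)-3-[(3E)-3-methylhexa-3,5-dien-1-yl]-3-(propan-2-yl)oxirane-2-carbaldehyde F3, methyl Grignard addition gives 1-[(2R,3R)-3-[(3E)-3-methylhexa-3,5-dien-1-yl]-3-(propan-2-yl)oxiran-2-yl]ethan-1-ol F4, and Dess–Martin oxidation gives 1-[(2S,3R)-3-[(3E)-3-methylhexa-3,5-dien-1-yl]-3-(propan-2-yl)oxiran-2-yl]ethan-1-one F5. Silylation as in step 8 gives triethyl({1-[(2S,3R)-3-[(3E)-3-methylhexa-3,5-dien-1-yl]-3-(propan-2-yl)oxiran-2-yl]ethenyl}oxy)silane F6. Catalytic TESOTf should give (3R,3aR,8aR)-8a-methyl-3-(propan-2-yl)-3-[(triethylsilyl)oxy]-2,3,3a,5,6,8a-hexahydroazulen-4(1H)-one F7, and fluoride gives (3R,3aR,8aR)-3-hydroxy-8a-methyl-3-(propan-2-yl)-2,3,3a,5,6,8a-hexahydroazulen-4(1H)-one F8. Evans–Saksena reduction gives (3R,3aS,4S,8aR)-8a-methyl-3-(propan-2-yl)-1,2,3,3a,4,5,6,8a-octahydroazulene-3,4-diol F9. Allylic hydroxylation with SeO2/t‑BuOOH at C8, the only allylic CH2, gives (3R,3aS,4S,8aR)-8a-methyl-3-(propan-2-yl)-1,2,3,3a,4,5,6,8a-octahydroazulene-3,4,6-triol F10 (C8 epimers). MnO2 oxidises only the allylic alcohol to (3R,3aS,4S,8aR)-3,4-dihydroxy-8a-methyl-3-(propan-2-yl)-2,3,3a,4,5,8a-hexahydroazulen-6(1H)-one F11. Non‑basic Petasis methylenation (Cp2TiMe2) then gives 18.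

**Step 4.** The reductive elimination may give propargyl (skipped enyne) product beside the allene, residual methylalane may methylate the bromide, and the vinylallene may oligomerise on palladium. The fallback reverses the polarity of the coupling; it sets out from 7 and returns at 10. Methylalumination followed by iodinolysis gives (2E,6E)-7-iodo-6-methyl-3-(propan-2-yl)hepta-2,6-dien-1-ol F12, and Stille coupling with tributyl(propa-1,2-dien-1-yl)stannane gives 10.

**Step 10.** The tertiary C4 hydroxyl may exchange onto boron too slowly, so that undirected hydride attack from the open α face takes over and gives the 6β alcohol. The fallback accepts that face and corrects it by inversion; it sets out from 17 and returns at 18. NaBH4/CeCl3 reduction gives (3R,3aS,4R,8aR)-8a-methyl-6-methylidene-3-(propan-2-yl)-1,2,3,3a,4,5,6,8a-octahydroazulene-3,4-diol F13. Mitsunobu reaction with 4‑nitrobenzoic acid gives (3R,3aS,4S,8aR)-3-hydroxy-8a-methyl-6-methylidene-3-(propan-2-yl)-1,2,3,3a,4,5,6,8a-octahydroazulen-4-yl 4-nitrobenzoate F14, and K2CO3/MeOH gives 18.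

**Step 11.** The vinyl epoxide 19 may ionise at its tertiary allylic C8–O bond under the vanadium/peroxide conditions (rearrangement or SN2′ opening), or oxygen delivery may be incomplete in face or site. The fallback replaces the epoxide by a tethered oxygen delivery; it sets out from 18 and returns at 20, bypassing 19. Boc2O/DMAP acylates only the secondary hydroxyl to give tert-butyl (3R,3aS,4S,8aR)-3-hydroxy-8a-methyl-6-methylidene-3-(propan-2-yl)-1,2,3,3a,4,5,6,8a-octahydroazulen-4-yl carbonate F15. IBr at −80 °C closes the six‑membered cyclic carbonate onto C8 from the α face, giving the 6α,8α-cyclic carbonate of 14-iodo-dauc-9-ene-4β,6α,8α-triol F16. Bu3SnH/AIBN removes iodine to give the 6α,8α-cyclic carbonate of dauc-9-ene-4β,6α,8α-triol F17, and K2CO3/MeOH gives 20.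

## Further compounds

F1 | step 9 | (2E,6E)-6-methyl-3-(propan-2-yl)nona-2,6,8-trien-1-ol | OC/C=C(\CC/C(C)=C/C=C)C(C)C
F2 | step 9 | [(2R,3R)-3-[(3E)-3-methylhexa-3,5-dien-1-yl]-3-(propan-2-yl)oxiran-2-yl]methanol | CC(C)[C@@]1(CC/C(C)=C/C=C)O[C@@H]1CO
F3 | step 9 | (2S,3R)-3-[(3E)-3-methylhexa-3,5-dien-1-yl]-3-(propan-2-yl)oxirane-2-carbaldehyde | CC(C)[C@@]1(CC/C(C)=C/C=C)O[C@@H]1C=O
F4 | step 9 | 1-[(2R,3R)-3-[(3E)-3-methylhexa-3,5-dien-1-yl]-3-(propan-2-yl)oxiran-2-yl]ethan-1-ol | CC(C)[C@@]1(CC/C(C)=C/C=C)O[C@@H]1C(C)O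
F5 | step 9 | 1-[(2S,3R)-3-[(3E)-3-methylhexa-3,5-dien-1-yl]-3-(propan-2-yl)oxiran-2-yl]ethan-1-one | CC(C)[C@@]1(CC/C(C)=C/C=C)O[C@@H]1C(C)=O
F6 | step 9 | triethyl({1-[(2S,3R)-3-[(3E)-3-methylhexa-3,5-dien-1-yl]-3-(propan-2-yl)oxiran-2-yl]ethenyl}oxy)silane | CC(C)[C@@]1(CC/C(C)=C/C=C)O[C@@H]1C(=C)O[Si](CC)(CC)CC
F7 | step 9 | (3R,3aR,8aR)-8a-methyl-3-(propan-2-yl)-3-[(triethylsilyl)oxy]-2,3,3a,5,6,8a-hexahydroazulen-4(1H)-one | CC(C)[C@]1(O[Si](CC)(CC)CC)CC[C@]2(C)C=CCCC(=O)[C@H]21
F8 | step 9 | (3R,3aR,8aR)-3-hydroxy-8a-methyl-3-(propan-2-yl)-2,3,3a,5,6,8a-hexahydroazulen-4(1H)-one | CC(C)[C@]1(O)CC[C@]2(C)C=CCCC(=O)[C@H]21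
F9 | step 9 | (3R,3aS,4S,8aR)-8a-methyl-3-(propan-2-yl)-1,2,3,3a,4,5,6,8a-octahydroazulene-3,4-diol | CC(C)[C@]1(O)CC[C@]2(C)C=CCC[C@H](O)[C@H]21
F10 | step 9 | (3R,3aS,4S,8aR)-8a-methyl-3-(propan-2-yl)-1,2,3,3a,4,5,6,8a-octahydroazulene-3,4,6-triol (C6 epimers) | CC(C)[C@]1(O)CC[C@]2(C)C=CC(O)C[C@H](O)[C@H]21
F11 | step 9 | (3R,3aS,4S,8aR)-3,4-dihydroxy-8a-methyl-3-(propan-2-yl)-2,3,3a,4,5,8a-hexahydroazulen-6(1H)-one | CC(C)[C@]1(O)CC[C@]2(C)C=CC(=O)C[C@H](O)[C@H]21
F12 | step 4 | (2E,6E)-7-iodo-6-methyl-3-(propan-2-yl)hepta-2,6-dien-1-ol | OC/C=C(\CC/C(C)=C/I)C(C)C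
F13 | step 10 | (3R,3aS,4R,8aR)-8a-methyl-6-methylidene-3-(propan-2-yl)-1,2,3,3a,4,5,6,8a-octahydroazulene-3,4-diol | CC(C)[C@]1(O)CC[C@]2(C)C=CC(=C)C[C@@H](O)[C@H]21
F14 | step 10 | (3R,3aS,4S,8aR)-3-hydroxy-8a-methyl-6-methylidene-3-(propan-2-yl)-1,2,3,3a,4,5,6,8a-octahydroazulen-4-yl 4-nitrobenzoate | CC(C)[C@]1(O)CC[C@]2(C)C=CC(=C)C[C@H](OC(=O)c3ccc(cc3)[N+](=O)[O-])[C@H]21
F15 | step 11 | tert-butyl (3R,3aS,4S,8aR)-3-hydroxy-8a-methyl-6-methylidene-3-(propan-2-yl)-1,2,3,3a,4,5,6,8a-octahydroazulen-4-yl carbonate | CC(C)[C@]1(O)CC[C@]2(C)C=CC(=C)C[C@H](OC(=O)OC(C)(C)C)[C@H]21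
F16 | step 11 | 6α,8α-cyclic carbonate of 14-iodo-dauc-9-ene-4β,6α,8α-triol | CC(C)[C@]1(O)CC[C@]2(C)C=C[C@@]3(CI)C[C@H](OC(=O)O3)[C@H]21
F17 | step 11 | 6α,8α-cyclic carbonate of dauc-9-ene-4β,6α,8α-triol | CC(C)[C@]1(O)CC[C@]2(C)C=C[C@@]3(C)C[C@H](OC(=O)O3)[C@H]21
A1 | alternative 1 | seco-diene for ring-closing metathesis: (1R,2S,3R)-2-[(1S,3R)-1,3-dihydroxy-3-methylpent-4-en-1-yl]-3-ethenyl-3-methyl-1-(propan-2-yl)cyclopentan-1-ol | CC(C)[C@]1(O)CC[C@](C)(C=C)[C@H]1[C@@H](O)C[C@@](C)(O)C=C
A2 | alternative 2 | ynyl vinylcyclopropane: tert-butyl({2-[(1E)-5-hydroxy-2-methyl-5-(propan-2-yl)hept-1-en-6-yn-1-yl]-1-methylcyclopropyl}oxy)dimethylsilane | CC(C)[C@@](O)(C#C)CC/C(C)=C/[C@@H]1C[C@@]1(C)O[Si](C)(C)C(C)(C)C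
A3 | alternative 2 | (5+2) cycloadduct: 8α-(tert-butyldimethylsilyloxy)dauca-5,9-dien-4β-ol | CC(C)[C@]1(O)CC[C@]2(C)C=C[C@](C)(O[Si](C)(C)C(C)(C)C)CC=C21
A4 | alternative 3 | (3S)-3-methyl-3-(4-methyl-3-oxopentyl)-6-methylidenecyclohept-4-en-1-one | CC(C)C(=O)CC[C@@]1(C)CC(=O)CC(=C)C=C1
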